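**Retrosynthetic overview**
1. Target 28 ⇐ C2 carbinol 27 (oxidation); 27 ⇐ acyclic diyne diol 25 by one-pot ring-closing alkyne metathesis (C9≡C10, 14-membered carbocycle) and transannular 5-exo-dig hydroalkoxylation (O–C9, oxolane with Z enol ether).
2. 25 ⇐ C1–C2 bond: Ni/Cr coupling of alkenyl bromide 24 (C10–C15, C12 acetate) with epoxy aldehyde 16 (C2–C9).
3. 16 ⇐ (S)-citronellal (gives C8): C6 by organocatalytic chlorination/epoxide, C3=C4 by carboalumination, oxirane by Sharpless epoxidation.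
4. 24 ⇐ methyl ketone 21: C12 by catalytic asymmetric Corey–Chaykovsky epoxidation, then propynyl opening and acetylation.
5. Ring order: oxirane (step 7), then carbocycle and oxolane together (step 13).

Assumption: cembrane numbering is used (C1 = isopropylidene-bearing carbon, C2 = ketone, C3–C4 = oxirane, C6/C9 = oxolane C–O carbons, C8 = CHMe, C12 = C(OAc)Me); reagents are not numbered; in steps 4 and 10 the catalyst antipode is the one that gives the stated configuration.

**Step 1**
Reactants: 1 (S)-citronellal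
Product: 3 (3S)-3,7-dimethyloct-6-en-1-yne, via enol nonaflate 2 (not isolated)
Conditions: C4F9SO2F, P2-Et phosphazene base, DMF, −30 °C to rt
Reagents that add atoms: none
Why: One-pot enol nonaflation and E2 elimination (aldehyde-to-alkyne dehydration) converts CH2–CHO into C≡CH without touching the stereocentre that becomes C8.

**Step 2**
Reactants: 3 (3S)-3,7-dimethyloct-6-en-1-yne
Product: 5 (4S)-4,8-dimethylnon-7-en-2-yne, via lithium acetylide 4 (not isolated)
Conditions: n-BuLi, THF, −78 °C; MeI, −78 °C to rt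
Reagents that add atoms: iodomethane CI
Why: Acetylide C-methylation (SN2) caps the alkyne for alkyne metathesis and distinguishes it from the terminal alkyne introduced in step 5.

**Step 3**
Reactants: 5 (4S)-4,8-dimethylnon-7-en-2-yne
Product: 7 (4S)-4-methylhept-5-ynal, via ozonide 6 (not isolated)
Conditions: O3 (1 equiv, indicator end point), CH2Cl2, −78 °C; PPh3
Reagents that add atoms: ozone [O-][O+]=O
Why: Chemoselective ozonolysis, because the electron-rich trisubstituted alkene reacts much faster than the internal alkyne, and reductive work-up gives the aldehyde.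

**Step 4**
Reactants: 7 (4S)-4-methylhept-5-ynal
Product: 10 (2R)-2-[(2S)-2-methylpent-3-yn-1-yl]oxirane, via chloroaldehyde 8 (not isolated), via chlorohydrin 9 (not isolated)
Conditions: NCS, 2,5-diphenylpyrrolidine (10 mol%, antipode giving the 2S chloride), CH2Cl2, 0 °C to rt; NaBH4, MeOH, 0 °C; aq. KOH, rt
Reagents that add atoms: none
Why: Enamine-catalysed enantioselective α-chlorination sets C6 under catalyst control, and borohydride reduction followed by Williamson closure with inversion gives the R terminal epoxide (one-pot aldehyde-to-epoxide sequence).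

**Step 5**
Reactants: 10 (2R)-2-[(2S)-2-methylpent-3-yn-1-yl]oxirane
Product: 11 (4R,6S)-6-methylnona-1,7-diyn-4-ol
Conditions: lithium acetylide–ethylenediamine, DMSO, rt; H2O
Reagents that add atoms: lithium acetylide–ethylenediamine complex [Li]C#C.NCCN
Why: SN2 epoxide opening by acetylide at the CH2 carbon leaves the C6–O bond intact, so the configuration is retained.

**Step 6**
Reactants: 11 (4R,6S)-6-methylnona-1,7-diyn-4-ol
Product: 14 (2E,5R,7S)-3,7-dimethyldec-2-en-8-yne-1,5-diol, via alkenylalane 12 (not isolated), via lithium alanate 13 (not isolated)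
Conditions: Me3Al (4 equiv), Cp2ZrCl2 (25 mol%), CH2Cl2, 0 °C to rt; n-BuLi, THF, −78 °C; (CH2O)n, −78 °C to rt
Reagents that add atoms: trimethylaluminium C[Al](C)C; formaldehyde (from paraformaldehyde) C=O
Why: Negishi zirconium-catalysed syn-carboalumination is selective for the terminal alkyne over the methyl-capped one and gives the E alkenylalane, whose ate complex is hydroxymethylated to the E trisubstituted allylic alcohol.

**Step 7**
Reactants: 14 (2E,5R,7S)-3,7-dimethyldec-2-en-8-yne-1,5-diol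
Product: 15 (2R,4S)-1-[(2S,3S)-3-(hydroxymethyl)-2-methyloxiran-2-yl]-4-methylhept-5-yn-2-ol
Conditions: Ti(OiPr)4 (10 mol%), L-(+)-DET (12 mol%), TBHP, 4 Å MS, CH2Cl2, −20 °C
Reagents that add atoms: tert-butyl hydroperoxide CC(C)(C)OO
Why: Sharpless asymmetric epoxidation of the primary E allylic alcohol with L-(+)-tartrate sets C3 and C4 by reagent control (same sense as geraniol to its 2S,3S epoxide), the homoallylic secondary OH being a much weaker director.

**Step 8**
Reactants: 15 (2R,4S)-1-[(2S,3S)-3-(hydroxymethyl)-2-methyloxiran-2-yl]-4-methylhept-5-yn-2-ol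
Product: 16 (2R,3S)-3-[(2R,4S)-2-hydroxy-4-methylhept-5-yn-1-yl]-3-methyloxirane-2-carbaldehyde
Conditions: TEMPO (10 mol%), PhI(OAc)2, CH2Cl2, rt
Reagents that add atoms: none
Why: Oxoammonium (TEMPO) oxidation is selective for the primary alcohol over the secondary one and is mild enough for the epoxide, whose trans geometry also prevents lactol formation.

**Step 9**
Reactants: 17 2-methyl-2-vinyl-1,3-dioxolane; 18 1,1-dibromo-2-methylprop-1-ene
Product: 21 5-bromo-6-methylhept-5-en-2-one, via alkylborane 19 (not isolated), via bromoalkenyl ketal 20 (not isolated)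
Conditions: 9-BBN, THF, 0 °C to rt; 18, PdCl2(dppf) (3 mol%), aq. K3PO4, DMF, rt; 1 M HCl, THF, rt
Reagents that add atoms: water O
Why: Anti-Markovnikov hydroboration and B-alkyl Suzuki–Miyaura mono-coupling with the gem-dibromoalkene (the two Br are equivalent and a second coupling to a tetrasubstituted alkene is slow), then acid hydrolysis of the ketal.

**Step 10**
Reactants: 21 5-bromo-6-methylhept-5-en-2-one
Product: 22 (2R)-2-(3-bromo-4-methylpent-3-en-1-yl)-2-methyloxirane
Conditions: Me3S(O)I, NaH, THF; La–Li3–tris(binaphthoxide) (5 mol%, BINOL antipode giving the R epoxide), (2,4,6-(MeO)3C6H2)3P=O (5 mol%), 5 Å MS, rt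
Reagents that add atoms: trimethylsulfoxonium iodide C[S+](C)(C)=O.[I-]
Why: Catalytic asymmetric Corey–Chaykovsky epoxidation of a methyl ketone sets C12 by catalyst control (about 90% ee expected for an alkyl methyl ketone, the minor C12 epimer being removed as a diastereomer after step 12).

**Step 11**
Reactants: 22 (2R)-2-(3-bromo-4-methylpent-3-en-1-yl)-2-methyloxirane
Product: 24 (5R)-8-bromo-5,9-dimethyldec-8-en-2-yn-5-yl acetate, via lithium alkoxide 23 (not isolated)
Conditions: 1-propynyllithium, THF/DMPU, 0 to 40 °C; Ac2O, DMAP (cat.), 0 °C to rt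
Reagents that add atoms: 1-propynyllithium [Li]C#CC; acetic anhydride CC(=O)OC(C)=O
Why: SN2 opening of the 2,2-disubstituted epoxide at CH2 (no Lewis acid, so no Meinwald rearrangement) followed by in-situ O-acylation of the tertiary alkoxide leaves the C12–O bond and configuration untouched.

**Step 12**
Reactants: 24 (5R)-8-bromo-5,9-dimethyldec-8-en-2-yn-5-yl acetate; 16 (2R,3S)-3-[(2R,4S)-2-hydroxy-4-methylhept-5-yn-1-yl]-3-methyloxirane-2-carbaldehyde
Product: 25 (5R)-8-{hydroxy[(2S,3S)-3-[(2R,4S)-2-hydroxy-4-methylhept-5-yn-1-yl]-3-methyloxiran-2-yl]methyl}-5,9-dimethyldec-8-en-2-yn-5-yl acetate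
Conditions: CrCl2 (6 equiv), NiCl2 (2 mol%), DMSO/THF, rt
Reagents that add atoms: none
Why: Nozaki–Hiyama–Kishi coupling adds the alkenylchromium chemoselectively to the aldehyde in the presence of acetate, epoxide, free OH and internal alkynes, placing the isopropylidene regiospecifically, and the new C2 carbinol (epimer mixture) is oxidised later.

**Step 13**
Reactants: 25 (5R)-8-{hydroxy[(2S,3S)-3-[(2R,4S)-2-hydroxy-4-methylhept-5-yn-1-yl]-3-methyloxiran-2-yl]methyl}-5,9-dimethyldec-8-en-2-yn-5-yl acetate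
Product: 27 (2ξ,3S,4S,6R,8S,9Z,12R)-12-acetoxy-3,4:6,9-diepoxycembra-1(15),9-dien-2-ol, via cycloalkyne diol 26 (not isolated)
Conditions: Mo alkylidyne with tripodal silanolate ligand (15 mol%), 5 Å MS, toluene (2 mM), 60 °C; then (JohnPhos)Au(MeCN)SbF6 (5 mol%), rt
Reagents that add atoms: none
Why: Proposed new method: a protic-group-tolerant Mo alkylidyne closes the 14-membered cycloalkyne by ring-closing alkyne metathesis with loss of but-2-yne, and a cationic Au(I) π-acid added to the same flask then effects transannular anti-oxyauration/protodeauration of C6–OH onto C9 (5-exo-dig, favoured over 6-endo because the homopropargylic acetate inductively deactivates C10), which fixes the Z enol ether (O and C11 cis) and the trans oxolane from the existing C6 and C8 centres; the closest known reaction types are RCAM and separate Au- or Pt-catalysed transannular alkynol hydroalkoxylation.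

**Step 14**
Reactants: 27 (2ξ,3S,4S,6R,8S,9Z,12R)-12-acetoxy-3,4:6,9-diepoxycembra-1(15),9-dien-2-ol
Product: 28 (3R,4S,6R,8S,9Z,12R)-12-acetoxy-3,4:6,9-diepoxycembra-1(15),9-dien-2-one
Conditions: Dess–Martin periodinane, pyridine, CH2Cl2, 0 °C to rt
Reagents that add atoms: none
Why: Buffered Dess–Martin oxidation of the only remaining alcohol gives the epoxy enone without base, so the isopropylidene cannot deconjugate, the enol ether is not hydrolysed and no stereocentre is touched.

**Compound list**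
1 | (S)-citronellal, (3S)-3,7-dimethyloct-6-enal | CC(C)=CCC[C@@H](CC=O)C | starting material
2 | (3S)-3,7-dimethylocta-1,6-dien-1-yl nonafluorobutane-1-sulfonate (E/Z) | CC(C)=CCC[C@@H](C=COS(=O)(=O)C(F)(F)C(F)(F)C(F)(F)C(F)(F)F)C | intermediate
3 | (3S)-3,7-dimethyloct-6-en-1-yne | CC(C)=CCC[C@@H](C#C)C | intermediate
4 | lithium (3S)-3,7-dimethyloct-6-en-1-yn-1-ide | CC(C)=CCC[C@@H](C#C[Li])C | intermediate
5 | (4S)-4,8-dimethylnon-7-en-2-yne | CC(C)=CCC[C@@H](C#CC)C | intermediate
6 | 3,3-dimethyl-5-[(3S)-3-methylhex-4-yn-1-yl]-1,2,4-trioxolane | CC1(C)OOC(CC[C@@H](C#CC)C)O1 | intermediate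
7 | (4S)-4-methylhept-5-ynal | O=CCC[C@@H](C#CC)C | intermediate
8 | (2S,4S)-2-chloro-4-methylhept-5-ynal | Cl[C@H](C=O)C[C@@H](C#CC)C | intermediate
9 | (2S,4S)-2-chloro-4-methylhept-5-yn-1-ol | Cl[C@H](CO)C[C@@H](C#CC)C | intermediate
10 | (2R)-2-[(2S)-2-methylpent-3-yn-1-yl]oxirane | C1O[C@@H]1C[C@@H](C#CC)C | intermediate
11 | (4R,6S)-6-methylnona-1,7-diyn-4-ol | O[C@H](C[C@@H](C#CC)C)CC#C | intermediate
12 | dimethyl[(1E,4R,6S)-4-(dimethylalumanyloxy)-2,6-dimethylnon-1-en-7-yn-1-yl]alumane | C[Al](C)O[C@H](C[C@@H](C#CC)C)C/C(C)=C/[Al](C)C | intermediate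
13 | lithium butyl ate complex of 12 (butyl on the alkenyl aluminium) | C[Al](C)O[C@H](C[C@@H](C#CC)C)C/C(C)=C/[Al-](C)(C)CCCC.[Li+] | intermediate
14 | (2E,5R,7S)-3,7-dimethyldec-2-en-8-yne-1,5-diol | O[C@H](C[C@@H](C#CC)C)C/C(C)=C/CO | intermediate
15 | (2R,4S)-1-[(2S,3S)-3-(hydroxymethyl)-2-methyloxiran-2-yl]-4-methylhept-5-yn-2-ol | O[C@H](C[C@@H](C#CC)C)C[C@]1(C)O[C@H]1CO | intermediate
16 | (2R,3S)-3-[(2R,4S)-2-hydroxy-4-methylhept-5-yn-1-yl]-3-methyloxirane-2-carbaldehyde | O[C@H](C[C@@H](C#CC)C)C[C@]1(C)O[C@H]1C=O | intermediate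
17 | 2-methyl-2-vinyl-1,3-dioxolane | C=CC1(C)OCCO1 | starting material
18 | 1,1-dibromo-2-methylprop-1-ene | CC(C)=C(Br)Br | starting material
19 | 9-[2-(2-methyl-1,3-dioxolan-2-yl)ethyl]-9-borabicyclo[3.3.1]nonane | CC1(CCB2C3CCCC2CCC3)OCCO1 | intermediate
20 | 2-(3-bromo-4-methylpent-3-en-1-yl)-2-methyl-1,3-dioxolane | CC(C)=C(Br)CCC1(C)OCCO1 | intermediate
21 | 5-bromo-6-methylhept-5-en-2-one | CC(=O)CCC(Br)=C(C)C | intermediate
22 | (2R)-2-(3-bromo-4-methylpent-3-en-1-yl)-2-methyloxirane | O1C[C@@]1(C)CCC(Br)=C(C)C | intermediate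
23 | lithium (5R)-8-bromo-5,9-dimethyldec-8-en-2-yn-5-olate | [Li+].[O-][C@@](CCC(Br)=C(C)C)(C)CC#CC | intermediate
24 | (5R)-8-bromo-5,9-dimethyldec-8-en-2-yn-5-yl acetate | CC(=O)O[C@@](CCC(Br)=C(C)C)(C)CC#CC | intermediate
25 | (5R)-8-{hydroxy[(2S,3S)-3-[(2R,4S)-2-hydroxy-4-methylhept-5-yn-1-yl]-3-methyloxiran-2-yl]methyl}-5,9-dimethyldec-8-en-2-yn-5-yl acetate (C2 carbinol epimers) | O[C@H](C[C@@H](C#CC)C)C[C@]1(C)O[C@H]1C(O)C(=C(C)C)CC[C@@](C)(OC(C)=O)CC#CC | intermediate
26 | (2ξ,3S,4S,6R,8S,12R)-12-acetoxy-3,4-epoxycembr-1(15)-en-9-yne-2,6-diol | O[C@H](C[C@@H](C#C2)C)C[C@]1(C)O[C@H]1C(O)C(=C(C)C)CC[C@@](C)(OC(C)=O)C2 | intermediate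
27 | (2ξ,3S,4S,6R,8S,9Z,12R)-12-acetoxy-3,4:6,9-diepoxycembra-1(15),9-dien-2-ol | CC(=O)O[C@@]1(C)C/C=C2\O[C@H](C[C@@H]2C)C[C@]2(C)O[C@H]2C(O)C(=C(C)C)CC1 | intermediate
28 | (3R,4S,6R,8S,9Z,12R)-12-acetoxy-3,4:6,9-diepoxycembra-1(15),9-dien-2-one (CNP0162736.1) | CC(=O)O[C@@]1(C)C/C=C2\O[C@H](C[C@@H]2C)C[C@]2(C)O[C@H]2C(=O)C(=C(C)C)CC1 | target

**Totals**
Total step count: 14 (east branch steps 1–8, west branch steps 9–11, endgame steps 12–14).
Longest linear sequence: 11 steps (1–8, then 12–14).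

**Steps most likely to fail, with fallbacks**

Step 13 is the riskiest. The Mo alkylidyne must tolerate two free hydroxyls, an epoxide and an α-branched alkyne, and the gold catalyst must then work in the same flask without 6-endo closure or migration of the exocyclic enol ether into the ring. The fallback sets out from 25. Silylation of both hydroxyls (TESOTf, 2,6-lutidine) gives the 2,6-bis(triethylsilyl) ether F1. Alkyne metathesis on this aprotic substrate gives the cycloalkyne bis(triethylsilyl) ether F2, which is isolated. HF·pyridine then frees the cycloalkyne diol 26, now isolated, and a neutral π-acid (PtCl2, toluene) in a separate flask closes the oxolane, coming back to the route at 27.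

Step 12 may fail because the tetrasubstituted alkenyl bromide can be slow in oxidative addition and the alkenylchromium is hindered. The fallback sets out from 22 and uses an alkenyllithium, which requires a silyl ether in place of the acetate. Opening as in step 11 gives alkoxide 23, which is quenched with TESCl to give the triethylsilyl ether F3. Br/Li exchange (t-BuLi, −78 °C) gives the alkenyllithium F4, and 2.2 equiv of it add to aldehyde 16 to give the 12-OTES diol F5. The step 13 conditions take F5 through the cycloalkyne F6 (not isolated) to the enol ether alcohol F7. Dess–Martin oxidation gives the silyl-protected ketone F8, buffered fluoride (TBAF/AcOH) frees the tertiary alcohol F9, and acetylation (Ac2O, DMAP) comes back to the route at 28.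

Step 14 may fail because the hindered carbinol sits next to the epoxide and the acid-labile enol ether has to survive the oxidant. The fallback sets out from 25 and oxidises before cyclising. MnO2 is selective for the allylic C2 carbinol over the saturated C6–OH and gives the epoxy enone diyne F10. The one-pot sequence of step 13 applied to F10 runs through the cycloalkynone F11 (not isolated) and comes back to the route at 28, so the enol ether never meets an oxidant.

**Further compounds**
F1 | step 13 | 2,6-bis-O-triethylsilyl ether of 25 | CC[Si](CC)(CC)O[C@H](C[C@@H](C#CC)C)C[C@]1(C)O[C@H]1C(O[Si](CC)(CC)CC)C(=C(C)C)CC[C@@](C)(OC(C)=O)CC#CC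
F2 | step 13 | 2,6-bis-O-triethylsilyl ether of cycloalkyne 26 | CC[Si](CC)(CC)O[C@H](C[C@@H](C#C2)C)C[C@]1(C)O[C@H]1C(O[Si](CC)(CC)CC)C(=C(C)C)CC[C@@](C)(OC(C)=O)C2
F3 | step 12 | triethyl{[(5R)-8-bromo-5,9-dimethyldec-8-en-2-yn-5-yl]oxy}silane | CC[Si](CC)(CC)O[C@@](CCC(Br)=C(C)C)(C)CC#CC
F4 | step 12 | alkenyllithium from F3 (Li in place of Br) | CC[Si](CC)(CC)O[C@@](CCC([Li])=C(C)C)(C)CC#CC
F5 | step 12 | 12-O-triethylsilyl analogue of 25 (OTES in place of OAc) | O[C@H](C[C@@H](C#CC)C)C[C@]1(C)O[C@H]1C(O)C(=C(C)C)CC[C@@](C)(O[Si](CC)(CC)CC)CC#CC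
F6 | step 12 | 12-O-triethylsilyl analogue of cycloalkyne 26 | O[C@H](C[C@@H](C#C2)C)C[C@]1(C)O[C@H]1C(O)C(=C(C)C)CC[C@@](C)(O[Si](CC)(CC)CC)C2
F7 | step 12 | 12-O-triethylsilyl analogue of 27 | CC[Si](CC)(CC)O[C@@]1(C)C/C=C2\O[C@H](C[C@@H]2C)C[C@]2(C)O[C@H]2C(O)C(=C(C)C)CC1
F8 | step 12 | 12-O-triethylsilyl analogue of 28 | CC[Si](CC)(CC)O[C@@]1(C)C/C=C2\O[C@H](C[C@@H]2C)C[C@]2(C)O[C@H]2C(=O)C(=C(C)C)CC1
F9 | step 12 | 12-deacetyl 28 (tertiary alcohol) | O[C@@]1(C)C/C=C2\O[C@H](C[C@@H]2C)C[C@]2(C)O[C@H]2C(=O)C(=C(C)C)CC1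
F10 | step 14 | 2-oxo analogue of 25 (epoxy enone diyne with free 6-OH) | O[C@H](C[C@@H](C#CC)C)C[C@]1(C)O[C@H]1C(=O)C(=C(C)C)CC[C@@](C)(OC(C)=O)CC#CC
F11 | step 14 | 2-oxo analogue of cycloalkyne 26 | O[C@H](C[C@@H](C#C2)C)C[C@]1(C)O[C@H]1C(=O)C(=C(C)C)CC[C@@](C)(OC(C)=O)C2
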